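Start from the constants: none is given, so read what is needed from the two earlier runs.

| setting | north-east | west | Thursday's | Friday's | Saturday's |
|---|---|---|---|---|---|
| electrophile | 0.10 M | 0.10 M | 0.10 M | 0.10 M | 0.10 M |
| nucleophile | 1.4 equiv | 2.4 equiv | 1.20 equiv | 1.60 equiv | 2.00 equiv |
| solid base | 1.1 equiv | 1.1 equiv | 1.10 equiv | 1.10 equiv | 1.10 equiv |
| remark | run made earlier | run made earlier |  |  |  |
| time |  |  | 30 min | 30 min | 30 min |

| run | time / min | electrophile / % | target / % |
|---|---|---|---|
| north-east | 2.50 | 32.3 | 54.2 |
| north-east | 5.00 | 21.4 | 65.8 |
| north-east | 8.00 | 16.5 | 68.5 |
| north-east | 15.0 | 13.6 | 69.7 |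
| north-east | 30.0 | 8.1 | 71.6 |
| west | 2.50 | 13.4 | 79.3 |
| west | 8.00 | 0.2 | 91.4 |
| west | 15.0 | 2.1 | 93.4 |
| west | 20.0 | 0.1 | 94.1 |
| west | 30.0 | 0.4 | 93.3 |

(scatter of a reading: 1 percentage point)

- as a solid, counted per litre of solution: solid base
- at the start none of the solid base is in solution

- part of the electrophile that has reacted at the end, Thursday's
- part of the electrophile that has reacted at the end, Friday's
- part of the electrophile that has reacted at the end, Saturday's
- what raising the equivalents of nucleophile from its lowest to its highest value here does to the part of the electrophile that has reacted (changes below 5 percentage points count as none) (it rises / it falls / no change)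

Early in the north-east run the electrophile halves in 1.53 min. Its 30.0 min are far longer than that, about 19.6 half-lives, yet 8.1% of the electrophile stands there. So time is not what stops this flask.

Look at the target instead: it barely moves, from 69.7% to 71.6%. Treat nucleophile as the limiting reagent and read the nucleophile price, the equivalents of nucleophile gone per target formed: 1.96 equiv. Charge over price then gives an estimate of the target, 61.4% for Thursday's, 81.8% for Friday's. Saturday's estimate, 102%, lies above the electrophile charged, so reckon 100% reacted there.

Reacted electrophile is target plus what the readings do not show. That unseen share is 20.3% in the north-east run and 6.30% in the west run. A straight line between them gives 84.5% reacted for Thursday's and 99.3% for Friday's.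

That line is the weak link, for it reaches nothing soon after the west run. Bend it: let the share fall as the inverse square of the charge. From the north-east run this predicts 6.91% for the west run, close to the reading. Thursday's becomes 89.0% and Friday's 97.4%. The rise to Saturday's, 11 percentage points, is larger than 5 points.

The forecast gives 87.5%, 96% and 99.3%, and says it rises, with “nucleophile just suffices” at the top charge. Its first two lie below this reckoning.

The flask gives 90.3%, 96.1% and 99.9%: it rises, by 9.6 points.

    solid base ⇌ free base, rate k1*(cs1 - [free base]) while solid is left; crystals form when [free base] > cs1 (solubility = 3.20 mM, k = 0.0760 min⁻¹)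
    electrophile + nucleophile → acid set free + target (k = 6.20 M⁻¹ min⁻¹)
    nucleophile + acid set free ⇌ protonated nucleophile, settled at all times (K = 24000 M⁻¹)
    acid set free + free base ⇌ salt of the base, settled at all times (K = 79000 M⁻¹)
    2 electrophile → homo dimer (k = 0.790 M⁻¹ min⁻¹)

In Friday's flask half the making of target is done by 0.805 min, while the going into solution of solid base has 10% of its turnover behind it at 3.00 min. At 30.0 min Friday's holds protonated nucleophile at 0.0737 M against salt of the base at 0.00692 M, a price of 1.91 equiv. Now take Friday's flask with nucleophile at 2.70 equiv: charge over the price 1.96 equiv gives 138%, above the electrophile charged, so reckon 100% reacted. That flask gives 100% reacted at 30.0 min, with 94.0% target and 32% of its nucleophile charge left.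

The runs were generated by integration on assumed constants; scatter was added.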